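## Analysis of the target

The target 22 is a 2-aryl-3-isopropylchroman. Ring C is the dihydropyran O1–C2–C3–C4, fused at C4a/C8a to ring A, a phloroglucinol ring with the ether oxygen O1 at C8a, free hydroxyls at C5 and C7, a 3-methylbutanoyl group between them at C6 and hydrogen at C8. Ring B, bound to C2, is a hexasubstituted 2,4,6-trihydroxy-3,5-diformylphenyl group. The two stereocentres are adjacent, C2 (R) and C3 (S), with the aryl group at C2 and the isopropyl group at C3 trans on ring C. The sensitive sites are the two aromatic aldehydes and the ketone, the five chelated phenols and, above all, the C2–O1 bond: it is a benzylic ether next to a trioxygenated arene, and acid can ionize it with opening of ring C and loss of the C2 configuration. The synthesis is hard because C2 is crowded, because ring A needs O1 para to the acyl group with C8 free, and because the stereodiad has no functional group at C3 or C4 to lean on. The strategy rests on C4: it is a plain methylene between C4a of ring A and C3, so it can be read as the terminal carbon of a 1,1-disubstituted alkene C3=C4 in an acyclic aryl ether. Hydroboration of that alkene creates C3 under the influence of C2 and makes C4 a nucleophile for the bond to C4a.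

## Retrosynthetic reasoning

**22 to 21.** The five phenols are carried as methyl ethers, so the last operation is cleavage of the five O–CH3 bonds of 21. Methyl ethers survive alkyllithium, alkoxide, borane and palladium chemistry, and in 21 every one of them sits ortho to a carbonyl group, the position from which a boron trihalide removes them most readily.

**21 to 18 and 19.** The C6 ketone is traced back to a nitrile and the two ring B aldehydes to cyclic acetals. The bond cut is C(=O)–CH2 of the side chain, so the isobutyl group comes from 19; the imine 20 and both acetals fall in one aqueous acid treatment. A nitrile is chosen at C6 in place of the ketone for three reasons: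
- As a linear group it stays conjugated between its two methoxy neighbours and still activates the para position, whereas a ketone there is twisted out of the ring plane.
- It has no acidic α-hydrogen that would quench an alkoxide.
- A dialkylborane that hydroborates an alkene leaves it alone, so the chemoselectivity question of the ring-closing step disappears.

**18 to 16 (key disconnection).** The C4–C4a bond and the C3–H bond are cut, which opens ring C to the aryl ether 16 with a bromide at C4a and a 1,1-disubstituted alkene C3=C4. Cutting here, and not at O1–C2 or C2–C3, keeps C2 as a stereocentre that is already in place and can direct the new one. It also makes C4 the nucleophile (as the alkylborane 17) and the ring A carbon the electrophile, so no cation arises beside the C2–O1 bond. The forward reaction must deliver hydrogen to one face of the alkene and then join a primary alkylborane to a hindered aryl bromide.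

**16 to 9 and 14.** The O1–C8a bond is cut. The alkoxide 15 of the allylic alcohol 9 displaces fluoride from 14, in which fluorine is para to the nitrile and ortho to bromine. Forming the aryl–oxygen bond, and not the C2–oxygen bond, leaves the carbinol centre untouched, so the configuration of 9 passes unchanged into 16.

**14 to 10.** In 14 the nitrile must lie between the two methoxy groups and para to fluorine. Electrophilic substitution or directed metalation of a meta-dimethoxy fluoroarene would put the new group next to fluorine, so the pattern is built by substitution chemistry from 10, where all positions are fixed. Both fluorides ortho to the nitrile are exchanged for methoxy groups (11). The para bromide becomes fluoride by way of the arylmagnesium species 12 (13). The symmetry of 13 then allows only one monobromide (14).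

**9 to 1, 3 and 4.** The C2 stereocentre is set by catalyst-controlled reduction of enone 8, reached by oxidation of the racemic alcohol 7. Compound 7 is cut at the C2–C3 bond into aldehyde 2 and vinyllithium 6, which brings in C3, C4 and the isopropyl group in one piece. Vinyllithium 6 comes from sulfonylhydrazone 5 (from 3 and 4). Aldehyde 2 is the threefold-symmetric trialdehyde 1 with two of its three equivalent formyl groups masked.

## Alternatives that were turned down

**Alternative 1: carbonyl-ene closure of C3–C4.**
- Disconnection and key step: ring C would be closed from the aryl ether A1, which has a formyl group at C4a and a trisubstituted alkene on C2. An aluminium Lewis acid activates the ring A aldehyde, C3 bonds to the carbonyl carbon and an allylic hydrogen is transferred, giving the 3-isopropenylchroman-4-ol A2.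
- For: the fluoride needed for the ether synthesis would be ortho to a formyl group, a stronger activation than in the chosen route. The cyclic ene transition state should place the C2 and C3 substituents trans at least as reliably as an acyclic hydroboration.
- Against: A2 has a hydroxyl at C4 and an alkene in the side chain that the target lacks. Removing a benzylic C4–OH ortho and para to three oxygens invites elimination into ring C or ionization. The isopropenyl group would have to be hydrogenated beside aldehydes and benzylic C–O bonds. A1 is an allylic and benzylic aryl ether with three aldehydes, exposed to a strong Lewis acid that can ionize C2–O1.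
- Comparison: the chosen route delivers C4 as CH2 and C3 with its isopropyl group directly, under basic conditions, and saves two or three corrective steps.

**Alternative 2: ring A built last by [3+3] annulation.**
- Disconnection and key step: C8–C8a and C5–C6 are cut. The dianion of dione A4 attacks the ketene acetal carbon of the dihydropyran ester A3 with loss of methoxide, then acylates on the ester, and enolization gives A5.
- For: the substitution pattern of ring A is unambiguous by construction and its two phenols arrive free. This is stronger than the chosen route, which needs a fluorination step and a fivefold ether cleavage.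
- Against: A3 must already hold both stereocentres, so the C2/C3 problem is only moved into a separate synthesis that the annulation does not help. In the addition–elimination the ring oxygen can leave in place of methoxide, which opens ring C. The ring-closing acylation has to occur at a hindered ester under dianion conditions that can also deprotonate C4.
- Comparison: the chosen route uses C2 to set C3 in the ring-forming step itself and needs no pre-made stereodiad.

**Alternative 3: oxonium-ene (Prins) annulation of an ortho-prenyl phenol.**
- Disconnection and key step: O1–C2 and C2–C3 are cut. Phenol A6 condenses with one formyl group of 1 to an O-aryl oxocarbenium ion, which C3 of the prenyl alkene attacks; proton loss leaves the 3-isopropenylchroman A7.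
- For: it is the most convergent plan, with two bonds and ring C from two simple achiral pieces and no acetal protection. It is clearly stronger in step economy.
- Against: both stereocentres are created in an achiral cationic step, so the absolute configuration would depend on a chiral acid acting on a doubly ortho-substituted aldehyde. Acid closes an ortho-prenyl phenol to a 2,2-dimethylchroman in competition. 1 offers three equivalent aldehydes. The isopropenyl group again needs hydrogenation beside aldehydes.
- Comparison: the chosen route is longer, but it fixes the absolute configuration by a reagent-controlled reduction and relays it to C3.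

Key step: step 10

## Route

Remark: 1, 3, 4, 10 and 19 are taken as purchased materials.

Remark: the facial sense of the oxazaborolidine in step 5 is not asserted; whichever enantiomer proves to give 9 is used.

Step 1
Reactants: 1 2,4,6-trimethoxybenzene-1,3,5-tricarbaldehyde
Product: 2 3,5-bis(1,3-dioxolan-2-yl)-2,4,6-trimethoxybenzaldehyde
Conditions: HOCH2CH2OH (2.1 equiv), TsOH·H2O (5 mol %), toluene, reflux, Dean–Stark; chromatography, mono- and tris-acetal returned to 1 with aq. HCl/THF
Reagents that add atoms: ethylene glycol, OCCO
Why: Acid-catalysed acetalization with removal of water; the three formyl groups of 1 are equivalent, so any two give the same compound, the distribution should be close to statistical with 2 as the main component, and the other acetals are recycled by hydrolysis.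

Step 2
Reactants: 3 3-methylbutan-2-one; 4 2,4,6-tri(propan-2-yl)benzenesulfonohydrazide
Product: 5 (E)-N'-(3-methylbutan-2-ylidene)-2,4,6-tri(propan-2-yl)benzenesulfonohydrazide
Conditions: MeOH, conc. HCl (cat.), rt; crystallization
Reagents that add atoms: none
Why: Condensation of a ketone with a sulfonylhydrazide to the hydrazone, expected with the sulfonamido group anti to the isopropyl branch.

Step 3
Reactants: 5 (E)-N'-(3-methylbutan-2-ylidene)-2,4,6-tri(propan-2-yl)benzenesulfonohydrazide; 2 3,5-bis(1,3-dioxolan-2-yl)-2,4,6-trimethoxybenzaldehyde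
Product: 7 rac-1-[3,5-bis(1,3-dioxolan-2-yl)-2,4,6-trimethoxyphenyl]-3-methyl-2-methylidenebutan-1-ol, via 3-methylbut-1-en-2-yllithium 6 (not isolated)
Conditions: 5 (1.5 equiv), n-BuLi (3.0 equiv), TMEDA/hexane, −78 → 0 °C; then 2, THF, −78 °C → rt; aq. NH4Cl
Reagents that add atoms: none
Why: Shapiro reaction: the hydrazone dianion forms at the methyl group (the less substituted α-carbon, syn to the sulfonamide nitrogen) and loses sulfinate and dinitrogen to give vinyllithium 6, which adds 1,2 to the non-enolizable aldehyde 2; the carbinol is racemic at this stage.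

Step 4
Reactants: 7 rac-1-[3,5-bis(1,3-dioxolan-2-yl)-2,4,6-trimethoxyphenyl]-3-methyl-2-methylidenebutan-1-ol
Product: 8 1-[3,5-bis(1,3-dioxolan-2-yl)-2,4,6-trimethoxyphenyl]-3-methyl-2-methylidenebutan-1-one
Conditions: Dess–Martin periodinane (1.3 equiv), pyridine, CH2Cl2, 0 °C → rt
Reagents that add atoms: none
Why: Dess–Martin oxidation of a secondary allylic and benzylic alcohol to the aryl enone; pyridine buffers the acetic acid so that the dioxolanes stay on.

Step 5
Reactants: 8 1-[3,5-bis(1,3-dioxolan-2-yl)-2,4,6-trimethoxyphenyl]-3-methyl-2-methylidenebutan-1-one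
Product: 9 (1R)-1-[3,5-bis(1,3-dioxolan-2-yl)-2,4,6-trimethoxyphenyl]-3-methyl-2-methylidenebutan-1-ol
Conditions: 2-methyl-CBS-oxazaborolidine [1-methyl-3,3-diphenyltetrahydro-1H,3H-pyrrolo[1,2-c][1,3,2]oxazaborole] (20 mol %, the enantiomer that gives the R carbinol), catecholborane (1.5 equiv), toluene, −78 → −40 °C; MeOH, then aq. NaOH
Reagents that add atoms: none
Why: Corey–Bakshi–Shibata reduction of an enone (1,2-reduction): the catalyst binds the carbonyl oxygen on the side of the smaller substituent and delivers hydride from the boron-bound reagent to one face, with the aryl group as the large substituent by analogy with aryl alkyl ketones and the face chosen by the catalyst enantiomer to give the R carbinol; catecholborane is used because it does not hydroborate the alkene at this temperature.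

Step 6
Reactants: 10 4-bromo-2,6-difluorobenzonitrile
Product: 11 4-bromo-2,6-dimethoxybenzonitrile
Conditions: NaOMe (2.5 equiv), MeOH, 65 °C
Reagents that add atoms: sodium methoxide, [Na+].[O-]C
Why: Twofold nucleophilic aromatic substitution by addition–elimination; both fluorides are ortho to the nitrile and far better nucleofuges than the para bromide, which stays.

Step 7
Reactants: 11 4-bromo-2,6-dimethoxybenzonitrile
Product: 13 4-fluoro-2,6-dimethoxybenzonitrile, via arylmagnesium chloride 12 (not isolated)
Conditions: iPrMgCl·LiCl (1.1 equiv), THF, −20 °C; solvent exchange to CH2Cl2/perfluorodecalin (4:1); (PhSO2)2NF (1.3 equiv), 0 °C → rt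
Reagents that add atoms: N-fluorobenzenesulfonimide, O=S(=O)(c1ccccc1)N(F)S(=O)(=O)c1ccccc1
Why: Bromine–magnesium exchange at the bromide para to the nitrile, then electrophilic fluorination of the aryl Grignard reagent by an N–F reagent; the hindered nitrile tolerates the arylmagnesium species at low temperature and the non-ethereal solvent suppresses hydrogen abstraction.

Step 8
Reactants: 13 4-fluoro-2,6-dimethoxybenzonitrile
Product: 14 3-bromo-4-fluoro-2,6-dimethoxybenzonitrile
Conditions: NBS (1.05 equiv), CF3SO3H (10 mol %), MeCN, rt
Reagents that add atoms: N-bromosuccinimide, O=C1CCC(=O)N1Br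
Why: Electrophilic aromatic bromination; the two free positions of 13 are equivalent and each is ortho to one methoxy group and para to the other, so only one monobromide can form, and the first bromine slows a second substitution.

Step 9
Reactants: 9 (1R)-1-[3,5-bis(1,3-dioxolan-2-yl)-2,4,6-trimethoxyphenyl]-3-methyl-2-methylidenebutan-1-ol; 14 3-bromo-4-fluoro-2,6-dimethoxybenzonitrile
Product: 16 4-{[(1R)-1-[3,5-bis(1,3-dioxolan-2-yl)-2,4,6-trimethoxyphenyl]-3-methyl-2-methylidenebutyl]oxy}-3-bromo-2,6-dimethoxybenzonitrile, via sodium alkoxide 15 (not isolated)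
Conditions: NaH (1.2 equiv), DMF, 0 °C; then 14 (1.1 equiv), 0 °C → rt
Reagents that add atoms: none
Why: Nucleophilic aromatic substitution of fluoride by an alkoxide; the fluorine of 14 is para to a nitrile that stays conjugated between its methoxy neighbours and ortho to bromine, and 14 has no acidic C–H to quench the alkoxide; the carbinol C–O bond is not involved, so the R configuration of 9 is carried into 16.

Step 10
Reactants: 16 4-{[(1R)-1-[3,5-bis(1,3-dioxolan-2-yl)-2,4,6-trimethoxyphenyl]-3-methyl-2-methylidenebutyl]oxy}-3-bromo-2,6-dimethoxybenzonitrile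
Product: 18 (2R,3S)-2-[3,5-bis(1,3-dioxolan-2-yl)-2,4,6-trimethoxyphenyl]-5,7-dimethoxy-3-(propan-2-yl)-3,4-dihydro-2H-chromene-6-carbonitrile, via B-alkyl-9-BBN 17 (not isolated)
Conditions: 9-BBN (9-borabicyclo[3.3.1]nonane dimer, 2.0 equiv B–H), THF, 0 → 40 °C; then degassed 3 M aq. K3PO4 (3 equiv), Pd(dppf)Cl2·CH2Cl2 (10 mol %), DMF, 70 °C
Reagents that add atoms: none
Why: Hydroboration followed by intramolecular B-alkyl Suzuki–Miyaura coupling; the closest known reaction type is the anti-selective 9-BBN hydroboration of 1,1-disubstituted allylic ethers joined to cross-coupling of the primary alkylborane with an aryl bromide. 9-BBN adds with boron at the terminal carbon C4 and hydrogen at C3 through a four-centre transition state in which the C2–H bond lies inside next to the bulky borane, the ring B aryl group stands anti to the forming C3–H bond and the aryloxy group points outside; hydrogen therefore arrives on the alkene face opposite ring B, which makes C3 S, the 1,2-anti relationship that becomes 2,3-trans in the ring, so the C2 stereocentre of 16 is the controlling element. Zerovalent palladium, formed from Pd(dppf)Cl2, inserts into the C4a–Br bond, the base-activated borate of 17 transfers the C4 methylene to palladium within the same molecule, and reductive elimination from the seven-membered aryl(alkyl)palladium chelate forms C4–C4a and closes the six-membered ring C. The wide bite angle of dppf favours this reductive elimination over β-hydride loss from C3. The step needs facial selectivity in the hydroboration, secured by the size difference between the hexasubstituted aryl group and the aryloxy group at C2, and chemoselectivity of the borane, secured because nitrile, aryl bromide and acetals react far more slowly with 9-BBN than a terminal alkene. Hydroboration is driven to completion before palladium is added, since a remaining allylic aryl ether could ionize to an allylpalladium species. Because C4 is the nucleophile, the ring A carbon the electrophile and the medium basic, no positive charge develops next to the acid-labile C2–O1 bond and C2 cannot epimerize.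

Step 11
Reactants: 18 (2R,3S)-2-[3,5-bis(1,3-dioxolan-2-yl)-2,4,6-trimethoxyphenyl]-5,7-dimethoxy-3-(propan-2-yl)-3,4-dihydro-2H-chromene-6-carbonitrile; 19 isobutyllithium (2-methylpropyllithium)
Product: 21 5-[(2R,3S)-5,7-dimethoxy-6-(3-methylbutanoyl)-3-(propan-2-yl)-3,4-dihydro-2H-chromen-2-yl]-2,4,6-trimethoxybenzene-1,3-dicarbaldehyde, via N–H ketimine 20 (not isolated)
Conditions: 19 (2.5 equiv), Et2O/THF, −78 → −20 °C; then 2 M aq. HCl, THF, 50 °C
Reagents that add atoms: water, O
Why: Addition of an alkyllithium to an aryl nitrile stops at the lithium ketimide; aqueous acid then hydrolyses the hindered ketimine 20 to the ketone and both dioxolanes to the aldehydes in one operation, the dioxolanes having shielded the formyl groups from 19.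

Step 12
Reactants: 21 5-[(2R,3S)-5,7-dimethoxy-6-(3-methylbutanoyl)-3-(propan-2-yl)-3,4-dihydro-2H-chromen-2-yl]-2,4,6-trimethoxybenzene-1,3-dicarbaldehyde
Product: 22 5-[(2R,3S)-5,7-dihydroxy-6-(3-methylbutanoyl)-3-(propan-2-yl)-3,4-dihydro-2H-chromen-2-yl]-2,4,6-trihydroxybenzene-1,3-dicarbaldehyde (CNP0551232.1)
Conditions: BBr3 (12 equiv), CH2Cl2, −78 → 0 °C; then MeOH, H2O
Reagents that add atoms: none
Why: Lewis acid cleavage of aryl methyl ethers; all five methoxy groups are ortho to a carbonyl group, but BCl3 would be expected to stop after the chelation-assisted cleavages, so the tribromide is used for all five. C2 and C3 are not touched, and ring B with two boron-complexed formyl groups gives little support to ionization of C2–O1.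

## Compound list

1 | 2,4,6-trimethoxybenzene-1,3,5-tricarbaldehyde | COc1c(C=O)c(OC)c(C=O)c(OC)c1C=O | starting material
2 | 3,5-bis(1,3-dioxolan-2-yl)-2,4,6-trimethoxybenzaldehyde | O=Cc1c(OC)c(C2OCCO2)c(OC)c(C3OCCO3)c1OC | intermediate
3 | 3-methylbutan-2-one | CC(C)C(C)=O | starting material
4 | 2,4,6-tri(propan-2-yl)benzenesulfonohydrazide | CC(C)c1cc(C(C)C)c(S(=O)(=O)NN)c(C(C)C)c1 | starting material
5 | (E)-N'-(3-methylbutan-2-ylidene)-2,4,6-tri(propan-2-yl)benzenesulfonohydrazide | C/C(=N\NS(=O)(=O)c1c(C(C)C)cc(C(C)C)cc1C(C)C)C(C)C | intermediate
6 | 3-methylbut-1-en-2-yllithium (not isolated) | [Li]C(=C)C(C)C | intermediate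
7 | rac-1-[3,5-bis(1,3-dioxolan-2-yl)-2,4,6-trimethoxyphenyl]-3-methyl-2-methylidenebutan-1-ol (racemate) | OC(C(=C)C(C)C)c1c(OC)c(C2OCCO2)c(OC)c(C3OCCO3)c1OC | intermediate
8 | 1-[3,5-bis(1,3-dioxolan-2-yl)-2,4,6-trimethoxyphenyl]-3-methyl-2-methylidenebutan-1-one | CC(C)C(=C)C(=O)c1c(OC)c(C2OCCO2)c(OC)c(C3OCCO3)c1OC | intermediate
9 | (1R)-1-[3,5-bis(1,3-dioxolan-2-yl)-2,4,6-trimethoxyphenyl]-3-methyl-2-methylidenebutan-1-ol | O[C@H](C(=C)C(C)C)c1c(OC)c(C2OCCO2)c(OC)c(C3OCCO3)c1OC | intermediate
10 | 4-bromo-2,6-difluorobenzonitrile | N#Cc1c(F)cc(Br)cc1F | starting material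
11 | 4-bromo-2,6-dimethoxybenzonitrile | N#Cc1c(OC)cc(Br)cc1OC | intermediate
12 | (4-cyano-3,5-dimethoxyphenyl)magnesium chloride, LiCl complex (not isolated) | N#Cc1c(OC)cc([Mg]Cl)cc1OC | intermediate
13 | 4-fluoro-2,6-dimethoxybenzonitrile | N#Cc1c(OC)cc(F)cc1OC | intermediate
14 | 3-bromo-4-fluoro-2,6-dimethoxybenzonitrile | N#Cc1c(OC)cc(F)c(Br)c1OC | intermediate
15 | sodium (1R)-1-[3,5-bis(1,3-dioxolan-2-yl)-2,4,6-trimethoxyphenyl]-3-methyl-2-methylidenebutan-1-olate (not isolated) | [Na+].[O-][C@H](C(=C)C(C)C)c1c(OC)c(C2OCCO2)c(OC)c(C3OCCO3)c1OC | intermediate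
16 | 4-{[(1R)-1-[3,5-bis(1,3-dioxolan-2-yl)-2,4,6-trimethoxyphenyl]-3-methyl-2-methylidenebutyl]oxy}-3-bromo-2,6-dimethoxybenzonitrile | N#Cc1c(OC)cc(O[C@H](C(=C)C(C)C)c2c(OC)c(C3OCCO3)c(OC)c(C4OCCO4)c2OC)c(Br)c1OC | intermediate
17 | 4-{[(1R,2S)-1-[3,5-bis(1,3-dioxolan-2-yl)-2,4,6-trimethoxyphenyl]-2-(9-borabicyclo[3.3.1]nonan-9-ylmethyl)-3-methylbutyl]oxy}-3-bromo-2,6-dimethoxybenzonitrile (not isolated) | C1CCC2CCCC1B2C[C@@H](C(C)C)[C@H](c1c(OC)c(C3OCCO3)c(OC)c(C4OCCO4)c1OC)Oc1cc(OC)c(C#N)c(OC)c1Br | intermediate
18 | (2R,3S)-2-[3,5-bis(1,3-dioxolan-2-yl)-2,4,6-trimethoxyphenyl]-5,7-dimethoxy-3-(propan-2-yl)-3,4-dihydro-2H-chromene-6-carbonitrile | N#Cc1c(OC)cc2c(c1OC)C[C@@H](C(C)C)[C@H](c1c(OC)c(C3OCCO3)c(OC)c(C4OCCO4)c1OC)O2 | intermediate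
19 | isobutyllithium (2-methylpropyllithium) | [Li]CC(C)C | starting material
20 | 1-[(2R,3S)-2-[3,5-bis(1,3-dioxolan-2-yl)-2,4,6-trimethoxyphenyl]-5,7-dimethoxy-3-(propan-2-yl)-3,4-dihydro-2H-chromen-6-yl]-3-methylbutan-1-imine (not isolated) | CC(C)CC(=N)c1c(OC)cc2c(c1OC)C[C@@H](C(C)C)[C@H](c1c(OC)c(C3OCCO3)c(OC)c(C4OCCO4)c1OC)O2 | intermediate
21 | 5-[(2R,3S)-5,7-dimethoxy-6-(3-methylbutanoyl)-3-(propan-2-yl)-3,4-dihydro-2H-chromen-2-yl]-2,4,6-trimethoxybenzene-1,3-dicarbaldehyde | CC(C)CC(=O)c1c(OC)cc2c(c1OC)C[C@@H](C(C)C)[C@H](c1c(OC)c(C=O)c(OC)c(C=O)c1OC)O2 | intermediate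
22 | 5-[(2R,3S)-5,7-dihydroxy-6-(3-methylbutanoyl)-3-(propan-2-yl)-3,4-dihydro-2H-chromen-2-yl]-2,4,6-trihydroxybenzene-1,3-dicarbaldehyde | CC(C)CC(=O)c1c(O)cc2c(c1O)C[C@@H](C(C)C)[C@H](c1c(O)c(C=O)c(O)c(C=O)c1O)O2 | target

## Step count and least certain steps

Total: 12 steps. Longest linear sequence: 8 steps (from 1 through 2, 7, 8, 9, 16, 18 and 21 to 22; equally from 3 through 5). The ring A branch from 10 to 22 is 7 steps.

**Step 10 (key step).** Two things may go wrong. Facial discrimination in the hydroboration may be poor, because the isopropyl group on the alkene presses against whichever C2 substituent sits outside and can erode the preference for the transition state described. Oxidative addition at the electron-rich, doubly ortho-substituted C4a–Br bond and transmetalation of the β-branched alkylborane may be slow, leaving room for protodeboronation or β-hydride loss. The fallback separates the two events and changes the ring closure. It sets out from 16: hydroboration with 9-BBN and oxidation with NaBO3·4H2O give the primary alcohol F1, at which stage the C3 epimers can be separated by chromatography. I2, PPh3 and imidazole convert it to the iodide F2, and Zn dust with LiCl in THF inserts to give the alkylzinc iodide F3. Intramolecular Negishi coupling with Pd(OAc)2 and SPhos closes ring C, and the route is rejoined at 18.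

**Step 5.** The enantioselectivity may be low, because a twisted hexasubstituted aryl group and a branched vinyl group are not clearly ranked as large and small by the catalyst, and because uncatalysed reduction can compete at a hindered carbonyl.

**Step 7.** Fluorine transfer to the arylmagnesium intermediate may lose out to electron transfer and protonation, so that the carbon–fluorine bond does not form cleanly and the product is hard to purify. The fallback does without the fluoride. It sets out from 11: bromination with NBS gives 3,4-dibromo-2,6-dimethoxybenzonitrile F4, and the bromide para to the nitrile is used as the nucleofuge toward alkoxide 15 in DMSO at 50–60 °C, the meta bromide being unactivated. The route is rejoined at 16.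

**Step 11.** The alkyllithium may displace a methoxy group ortho to the nitrile or metalate C8 in competition with addition to the hindered nitrile. The warm acid needed for the hindered ketimine may also ionize C2–O1 before the acetals are gone. The fallback goes through the aldehyde oxidation level and sets out from 18. iBu2AlH at −78 °C with buffered hydrolysis gives the C6 aldehyde F5. iBuMgBr adds to give the secondary alcohol F6 as a mixture at the new carbinol, and Dess–Martin oxidation gives the bis-dioxolane ketone F7. Brief treatment with 1 M aq. HCl in THF at rt removes the dioxolanes, and the route is rejoined at 21.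

**Step 12.** The Lewis acid may cleave the C2–O1 benzylic ether, with opening of ring C and loss of the C2 configuration, or the last methyl ether may resist. The fallback replaces Lewis acid cleavage by nucleophilic dealkylation. It sets out from 21: NaSEt in DMF at 110 °C attacks the methyl groups, each departing phenoxide being stabilized by its ortho carbonyl group, and acidification returns the route at 22 without a new intermediate.

## Further compounds

F1 | step 10 | 4-{[(1R,2R)-1-[3,5-bis(1,3-dioxolan-2-yl)-2,4,6-trimethoxyphenyl]-2-(hydroxymethyl)-3-methylbutyl]oxy}-3-bromo-2,6-dimethoxybenzonitrile | OC[C@@H](C(C)C)[C@H](c1c(OC)c(C2OCCO2)c(OC)c(C3OCCO3)c1OC)Oc1cc(OC)c(C#N)c(OC)c1Br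
F2 | step 10 | 4-{[(1R,2S)-1-[3,5-bis(1,3-dioxolan-2-yl)-2,4,6-trimethoxyphenyl]-2-(iodomethyl)-3-methylbutyl]oxy}-3-bromo-2,6-dimethoxybenzonitrile | IC[C@@H](C(C)C)[C@H](c1c(OC)c(C2OCCO2)c(OC)c(C3OCCO3)c1OC)Oc1cc(OC)c(C#N)c(OC)c1Br
F3 | step 10 | [(2S)-2-{(R)-[3,5-bis(1,3-dioxolan-2-yl)-2,4,6-trimethoxyphenyl](2-bromo-4-cyano-3,5-dimethoxyphenoxy)methyl}-3-methylbutyl]zinc iodide | I[Zn]C[C@@H](C(C)C)[C@H](c1c(OC)c(C2OCCO2)c(OC)c(C3OCCO3)c1OC)Oc1cc(OC)c(C#N)c(OC)c1Br
F4 | step 7 | 3,4-dibromo-2,6-dimethoxybenzonitrile | N#Cc1c(OC)cc(Br)c(Br)c1OC
F5 | step 11 | (2R,3S)-2-[3,5-bis(1,3-dioxolan-2-yl)-2,4,6-trimethoxyphenyl]-5,7-dimethoxy-3-(propan-2-yl)-3,4-dihydro-2H-chromene-6-carbaldehyde | O=Cc1c(OC)cc2c(c1OC)C[C@@H](C(C)C)[C@H](c1c(OC)c(C3OCCO3)c(OC)c(C4OCCO4)c1OC)O2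
F6 | step 11 | 1-[(2R,3S)-2-[3,5-bis(1,3-dioxolan-2-yl)-2,4,6-trimethoxyphenyl]-5,7-dimethoxy-3-(propan-2-yl)-3,4-dihydro-2H-chromen-6-yl]-3-methylbutan-1-ol (both epimers at the carbinol) | CC(C)CC(O)c1c(OC)cc2c(c1OC)C[C@@H](C(C)C)[C@H](c1c(OC)c(C3OCCO3)c(OC)c(C4OCCO4)c1OC)O2
F7 | step 11 | 1-[(2R,3S)-2-[3,5-bis(1,3-dioxolan-2-yl)-2,4,6-trimethoxyphenyl]-5,7-dimethoxy-3-(propan-2-yl)-3,4-dihydro-2H-chromen-6-yl]-3-methylbutan-1-one | CC(C)CC(=O)c1c(OC)cc2c(c1OC)C[C@@H](C(C)C)[C@H](c1c(OC)c(C3OCCO3)c(OC)c(C4OCCO4)c1OC)O2
F0 | step 12 | none | none
A1 | alternative 1 | 5-{(1R)-1-[2-formyl-3,5-dimethoxy-4-(3-methylbutanoyl)phenoxy]-3-methylbut-2-en-1-yl}-2,4,6-trimethoxybenzene-1,3-dicarbaldehyde | CC(C)CC(=O)c1c(OC)cc(O[C@H](C=C(C)C)c2c(OC)c(C=O)c(OC)c(C=O)c2OC)c(C=O)c1OC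
A2 | alternative 1 | 5-[4-hydroxy-5,7-dimethoxy-6-(3-methylbutanoyl)-3-(prop-1-en-2-yl)-3,4-dihydro-2H-chromen-2-yl]-2,4,6-trimethoxybenzene-1,3-dicarbaldehyde, 2,3-trans with C2 as in 21, both C4 epimers | CC(C)CC(=O)c1c(OC)cc2c(c1OC)C(O)[C@@H](C(C)=C)[C@H](c1c(OC)c(C=O)c(OC)c(C=O)c1OC)O2
A3 | alternative 2 | methyl (2R,3S)-2-[3,5-bis(1,3-dioxolan-2-yl)-2,4,6-trimethoxyphenyl]-6-methoxy-3-(propan-2-yl)-3,4-dihydro-2H-pyran-5-carboxylate | COC(=O)C1=C(OC)O[C@@H](c2c(OC)c(C3OCCO3)c(OC)c(C4OCCO4)c2OC)[C@H](C(C)C)C1
A4 | alternative 2 | 6-methylheptane-2,4-dione | CC(C)CC(=O)CC(C)=O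
A5 | alternative 2 | 1-[(2R,3S)-2-[3,5-bis(1,3-dioxolan-2-yl)-2,4,6-trimethoxyphenyl]-5,7-dihydroxy-3-(propan-2-yl)-3,4-dihydro-2H-chromen-6-yl]-3-methylbutan-1-one | CC(C)CC(=O)c1c(O)cc2c(c1O)C[C@@H](C(C)C)[C@H](c1c(OC)c(C3OCCO3)c(OC)c(C4OCCO4)c1OC)O2
A6 | alternative 3 | 1-[4-hydroxy-2,6-dimethoxy-3-(3-methylbut-2-en-1-yl)phenyl]-3-methylbutan-1-one | CC(C)CC(=O)c1c(OC)cc(O)c(CC=C(C)C)c1OC
A7 | alternative 3 | 5-[(2R,3S)-5,7-dimethoxy-6-(3-methylbutanoyl)-3-(prop-1-en-2-yl)-3,4-dihydro-2H-chromen-2-yl]-2,4,6-trimethoxybenzene-1,3-dicarbaldehyde | CC(C)CC(=O)c1c(OC)cc2c(c1OC)C[C@@H](C(C)=C)[C@H](c1c(OC)c(C=O)c(OC)c(C=O)c1OC)O2
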